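## Structural features

The target is an ether between two unequal halves: a 5-methylcoumarin (a benzene ring fused to an α-pyranone) whose C4 oxygen carries the chain, and a 2,2-dimethyl-4-methylidenecyclohexanone. They are joined by the chain C1–C5, which holds an E-trisubstituted alkene C2=C3 with a methyl on C3, so that C1 is both allylic and the alkyl carbon of a vinylogous ester. The carbocycle (C6–C11) holds the only stereocentre, C6, which is R (CIP order C11 > C7 > C5 > H). C6 is a tertiary allylic CH between the quaternary C11 (gem-dimethyl, next to the C10 ketone) and C7, which bears the exocyclic methylene, and no neighbouring stereocentre or heteroatom can relay induction to it. Fragile points are the allyl coumarinyl ether (ionisation, zerovalent palladium, thermal Claisen shift to C3 of the coumarin), the exocyclic alkene (migration to C6=C7 would erase the stereocentre) and the ketone with its C9 methylene (aldol chemistry). The real difficulty is the absolute configuration of this isolated tertiary centre beside a quaternary carbon, whereas the E-alkene and the ether are matters of fragment choice and ordering. The key step exploits the fact that C7 is a 1,1-disubstituted vinylic carbon bonded to C6: cutting C6–C7 opens the ring to a 2-bromoallyl unit (C7, its methylene, C8) and an E-allylic silyl ether (C6=C5–C4), so a 6-exo Heck closure rebuilds the cyclohexanone, keeps the vinylic carbon as the exocyclic methylene and turns C4 into the aldehyde that later carries the chain.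

## Logic of the disconnections

27 to 21 and 26: the C1–O bond to the coumarin C4 oxygen is cut first. It is the most labile bond, so it is made last and under neutral conditions, and the cut separates an achiral aromatic half from the chiral half. The forward step must alkylate the C4 oxygen of an ambident partner and substitute C1 without allylic shift.

21 through 20 to 14 and 18: with O1 silylated again (20), the C3–C4 bond between the alkene and the chain methylene is cut. The whole E-alkene with its methyl and C1 then sits in the small fragment 18, and 14 is the ring with a two-carbon arm ending at C4. The forward coupling needs a C4 organometallic that ignores the C10 ketone (zinc, 19) and must keep the alkene geometry.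

14 to 13 to 12: two functional-group changes at C4 (iodide from alcohol, alcohol from aldehyde) and no skeletal cut. The demand is that hydride distinguishes the aldehyde from the hindered ketone.

12 through 11 to 10: the C6–C7 ring bond is cut, and the C4 aldehyde is traced through its enol silyl ether to the C5=C6 alkene with a C4 silyl ether. Ring and stereocentre vanish together, leaving an acyclic, achiral precursor. The forward step must close the six-membered ring exo, choose one alkene face under ligand control and eliminate toward C4.

10 to 7 and 8: the C8–C9 bond is cut. 7 can enolise only at its methyl group, and 8 brings C7, the methylene, C8 and the bromine. The demand is monoalkylation at the allylic and not the vinylic bromide.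

7 back through 6, 5, 4, 3 and 2 to 1: the C5=C6 double bond is cut (olefination of a C6 aldehyde by a two-carbon ylide). The C10 ketone is parked as a carbinol so that the ester-level reduction needs no ketal. 1 supplies C6, C11 with both methyls, C10 and C9. The demands are oxidation of a primary hydroxyl beside a secondary one and silylation of the primary allylic hydroxyl only.

18 through 17 and 16 to 15: the C3–I bond is traced to a C3–Zr bond and that to the alkyne. The demand is syn addition with the metal on the methyl-bearing carbon.

26 through 25, 24 and 23 to 22: the lactone carbon C2 is removed (bonds C2–C3 and C2–O1, from a carbonate ester), then the acetyl C–CH3 bond. 22 fixes the position of the aromatic methyl group, so no regiochemical question arises.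

## Other disconnections considered

Alternative 1: The cut lies inside the chain, at C3–CH3 and C2–C1, and traces the allylic alcohol A1 to the terminal alkyne A2, both carrying C10 as a silyl-protected carbinol. The forward key step is Cp2ZrCl2-catalysed syn-methylalumination with Me3Al, followed by trapping of the alkenylalane ate complex with a one-carbon aldehyde.
- In favour: the E geometry is created in one flask by a syn addition, and no separate alkenyl halide fragment is needed.
- Against here: Me3Al does not tolerate the C10 ketone, so a second, useless stereocentre is carried and the ketone must be restored by desilylation and oxidation after the etherification, on the most fragile compound. A2 must still be made from a ring piece such as 14 by adding C3 and C2, and the setting of C6 is left unanswered.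
- Structure: both plans build the same chain; the alternative does it atom by atom on the ring fragment, the chosen plan joins two fragments at C3–C4.
- Mechanism: syn carbometalation should fix the geometry as reliably as syn hydrozirconation with a stereoretentive coupling, so the two are equal here. The alternative is the better plan in needing no sp3 organozinc beside a ketone and no second fragment.
- Step economy: from an aldehyde like 12 it would need ketone reduction and silylation, two-carbon homologation, carboalumination, etherification, desilylation and oxidation. The chosen plan needs five steps from 12 plus two for 18, so the alternative is longer on the main line.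

Alternative 2: The cut is the C4a–C5 bond of the coumarin, so the benzo ring is built and not bought. The forward key step is irradiation of the dienylpyranone A4 with I2: alkene isomerisation, 6π-electrocyclisation and dehydrogenation to A3.
- In favour: the place of the 5-methyl group is fixed by the bond that forms.
- Against here: 22 already carries the right substitution, the photochemical step needs dilution and a stoichiometric oxidant, and A3 is a methyl ether that must be demethylated to reach 26. The alternative does not touch C6.
- Structure: both plans give the same bicyclic partner, and on regiochemical certainty of the methyl group they are equal.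
- Mechanism: a photochemical pericyclic closure against a thermal Claisen-type condensation; the condensation scales more easily.
- Step economy: assembly of A4, photocyclisation and demethylation come to at least four steps against two from 22.

Alternative 3: The cut is the C8–C9 ring bond, with C6 taken from the chiral pool, (S)-limonene A7. The forward key step treats the chloro ketone A6 with LiN(SiMe3)2, and the C9 enolate displaces the allylic chloride at C8 (6-exo-tet) to give A5.
- In favour: the absolute configuration is inherited and needs no ligand control, and on this point the alternative is the better plan. Direct and allylic displacement give the same A5, and A5 already contains C5, C4, C3 and the C3 methyl.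
- Against here: the R centre of A5 maps onto the scarcer S enantiomer A7, because the CIP ranking of the two ring branches inverts. Reaching A6 needs oxidative opening of the ring alkene beside the isopropenyl group, differentiation of the two carbonyl termini, double methylation next to the stereocentre, conversion of an aldehyde to the C10 methyl ketone and allylic chlorination. After A5 the C2=C3 alkene must still be made by olefination of a methyl ketone, where E/Z control is usually incomplete, followed by ester reduction beside the C10 ketone.
- Structure: both plans deliver the same ring; the alternative brings more of the chain with it.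
- Mechanism: an enolate alkylation is more predictable than an asymmetric Heck insertion.
- Step economy: the chosen plan reaches 12 in seven steps and 21 in eleven; the alternative would need clearly more steps to A5 and several more to 21.

Key step: step 7

Assumption 1: (R)-BINAP is written as the antipode that delivers C7 to the Si face of C6 in 10; if the sense of induction is the reverse, (S)-BINAP is used with nothing else changed.
Assumption 2: compounds 2 to 6 carry a carbinol centre that step 5 oxidises away and are handled as racemates.

## Route

Step 1
Reactants: 1 ethyl 2,2-dimethyl-3-oxobutanoate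
Product: 2 rac-2,2-dimethylbutane-1,3-diol
Conditions: LiAlH4, THF, 0 → 25 °C
Reagents that add atoms: none
Why: Hydride reduction of ester and ketone together (LiAlH4 reduction); the ketone is deliberately stored as a secondary alcohol so that steps 2 and 3 need no ketal, and its configuration is irrelevant because step 5 removes it.

Step 2
Reactants: 2 rac-2,2-dimethylbutane-1,3-diol
Product: 4 rac-ethyl (E)-5-hydroxy-4,4-dimethylhex-2-enoate, via 3-hydroxy-2,2-dimethylbutanal 3 (not isolated)
Conditions: 2,2,6,6-tetramethylpiperidine-1-oxyl (10 mol%), PhI(OAc)2, CH2Cl2, 25 °C; then Ph3P=CHCO2Et, 40 °C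
Reagents that add atoms: ethyl (triphenylphosphoranylidene)acetate, CCOC(=O)C=P(c1ccccc1)(c1ccccc1)c1ccccc1
Why: The oxoammonium oxidation is much faster at the primary than at the hindered secondary hydroxyl, and aldehyde 3 has no α-hydrogen and cannot dehydrate. The stabilised ylide traps it in the same flask (one-pot oxidation–Wittig reaction) and should give the E-enoate, which cannot lactonise.

Step 3
Reactants: 4 rac-ethyl (E)-5-hydroxy-4,4-dimethylhex-2-enoate
Product: 5 rac-(E)-4,4-dimethylhex-2-ene-1,5-diol
Conditions: iBu2AlH (3.5 equiv), CH2Cl2, −78 → 0 °C
Reagents that add atoms: none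
Why: 1,2-Reduction of the conjugated ester to the allylic alcohol by the aluminium hydride, which leaves the alkene and its E geometry untouched; one equivalent is consumed by the free hydroxyl.

Step 4
Reactants: 5 rac-(E)-4,4-dimethylhex-2-ene-1,5-diol
Product: 6 rac-(E)-6-(tert-butyldimethylsilyloxy)-3,3-dimethylhex-4-en-2-ol
Conditions: TBSCl (1.05 equiv), imidazole, CH2Cl2, 0 °C
Reagents that add atoms: tert-butyldimethylsilyl chloride, CC(C)(C)[Si](C)(C)Cl
Why: Silylation is selective for the unhindered primary allylic hydroxyl over the secondary one, which is flanked by the quaternary carbon.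

Step 5
Reactants: 6 rac-(E)-6-(tert-butyldimethylsilyloxy)-3,3-dimethylhex-4-en-2-ol
Product: 7 (E)-6-(tert-butyldimethylsilyloxy)-3,3-dimethylhex-4-en-2-one
Conditions: Dess–Martin periodinane, CH2Cl2, 0 → 25 °C
Reagents that add atoms: none
Why: Dess–Martin oxidation of the secondary alcohol to the methyl ketone under near-neutral conditions that the allylic silyl ether tolerates; the quaternary carbon prevents the alkene from moving into conjugation.

Step 6
Reactants: 7 (E)-6-(tert-butyldimethylsilyloxy)-3,3-dimethylhex-4-en-2-one; 8 2,3-dibromopropene
Product: 10 (E)-8-bromo-1-(tert-butyldimethylsilyloxy)-4,4-dimethylnona-2,8-dien-5-one, via lithium enolate 9 (not isolated)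
Conditions: LiN(iPr)2, THF, −78 °C; then 8, DMPU, −78 → −20 °C
Reagents that add atoms: none
Why: Only the methyl group of 7 has α-hydrogens, so enolate 9 is regiodefined; it displaces the allylic bromide of 8 (enolate alkylation, SN2) while the vinylic bromide is inert and is kept for step 7.

Step 7
Reactants: 10 (E)-8-bromo-1-(tert-butyldimethylsilyloxy)-4,4-dimethylnona-2,8-dien-5-one
Product: 12 (R)-2-(2,2-dimethyl-6-methylidene-3-oxocyclohexyl)acetaldehyde, via silyl enol ether 11 (not isolated)
Conditions: Pd2(dba)3·CHCl3 (5 mol%), (R)-BINAP (12 mol%), Ag3PO4 (2 equiv), N-methylpyrrolidone, 70 °C; then 1 M HCl, THF, 0 → 25 °C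
Reagents that add atoms: none
Why: Zerovalent palladium carrying (R)-BINAP inserts into the vinylic C–Br bond and Ag3PO4 strips the bromide, so a cationic vinylpalladium with both phosphorus atoms still bound coordinates the C5=C6 alkene and adds across it syn, C7 to C6 and palladium to C5. β-Hydride elimination of a C4–H then gives silyl enol ether 11, Ag3PO4 takes up the acid and returns zerovalent palladium, and dilute acid hydrolyses 11 to 12. The closest known reaction type is the asymmetric intramolecular Heck cyclisation of alkenyl halides or triflates onto allylic silyl ethers under cationic conditions. The one new ring closes 6-exo-trig; 7-endo closure would require C7 to reach the far alkene carbon and is disfavoured by ring size. The C6 stereocentre is fixed in the insertion step by the axially chiral diphosphine, which has to present the Si face of C6 to C7 for the R configuration. The step needs elimination toward C4 and not toward C6–H: palladium on the exocyclic C5 is not locked anti to C6–H, so the preference rests on the two hydridic C–H bonds next to the silyloxy group, which are syn-accessible without rotating palladium away from C7, while Ag3PO4 suppresses hydride re-addition that would also drag the methylene into the ring. The gem-dimethyl group at C11 favours the folded rotamer and blocks conjugation of the alkene with the ketone, and the enol ether keeps the aldehyde masked from aldol addition by C9 while the mixture is hot.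

Step 8
Reactants: 12 (R)-2-(2,2-dimethyl-6-methylidene-3-oxocyclohexyl)acetaldehyde
Product: 13 (R)-3-(2-hydroxyethyl)-2,2-dimethyl-4-methylidenecyclohexan-1-one
Conditions: NaBH4 (0.5 equiv), CH2Cl2/EtOH, −78 °C
Reagents that add atoms: none
Why: Chemoselective borohydride reduction: at low temperature the aldehyde reacts far faster than the ketone, which is further shielded by the adjacent gem-dimethyl carbon. C6 is not α to either carbonyl and cannot epimerise.

Step 9
Reactants: 13 (R)-3-(2-hydroxyethyl)-2,2-dimethyl-4-methylidenecyclohexan-1-one
Product: 14 (R)-3-(2-iodoethyl)-2,2-dimethyl-4-methylidenecyclohexan-1-one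
Conditions: I2, PPh3, imidazole, CH2Cl2, 0 °C
Reagents that add atoms: iodine, II
Why: Appel-type iodination: the primary hydroxyl is activated on phosphorus and displaced by iodide (SN2) under neutral conditions that leave the ketone and the exocyclic alkene alone.

Step 10
Reactants: 15 but-2-yn-1-ol
Product: 16 tert-butyl(but-2-yn-1-yloxy)dimethylsilane
Conditions: TBSCl, imidazole, CH2Cl2, 25 °C
Reagents that add atoms: tert-butyldimethylsilyl chloride, CC(C)(C)[Si](C)(C)Cl
Why: Standard silylation of a primary alcohol; the silyl ether removes the acidic proton before hydrozirconation and is carried through the coupling.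

Step 11
Reactants: 16 tert-butyl(but-2-yn-1-yloxy)dimethylsilane
Product: 18 (E)-tert-butyl[(3-iodobut-2-en-1-yl)oxy]dimethylsilane, via alkenylzirconocene chloride 17 (not isolated)
Conditions: Cp2Zr(H)Cl (1.6 equiv), THF, 25 → 50 °C; then I2, 0 °C
Reagents that add atoms: iodine, II
Why: Hydrozirconation adds H and Zr syn, and with excess Cp2Zr(H)Cl at 50 °C the regioisomers should equilibrate to zirconium on the less hindered, methyl-bearing carbon. Iodinolysis of the C–Zr bond proceeds with retention and should give the E-iodide, with iodine trans to the silyloxymethyl group.

Step 12
Reactants: 14 (R)-3-(2-iodoethyl)-2,2-dimethyl-4-methylidenecyclohexan-1-one; 18 (E)-tert-butyl[(3-iodobut-2-en-1-yl)oxy]dimethylsilane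
Product: 20 (R)-3-[(E)-5-(tert-butyldimethylsilyloxy)-3-methylpent-3-en-1-yl]-2,2-dimethyl-4-methylidenecyclohexan-1-one, via alkylzinc iodide 19 (not isolated)
Conditions: Zn dust (BrCH2CH2Br, Me3SiCl activation), LiCl, THF, 35 °C; then 18, Pd(OAc)2 (2 mol%), SPhos (4 mol%), 25 °C
Reagents that add atoms: none
Why: Zinc inserts into the primary C–I bond to give 19, an organometallic that tolerates the ketone. Negishi coupling with the alkenyl iodide forms C3–C4 with retention of the E geometry, and the bulky biaryl phosphine lets reductive elimination outrun β-hydride elimination.

Step 13
Reactants: 20 (R)-3-[(E)-5-(tert-butyldimethylsilyloxy)-3-methylpent-3-en-1-yl]-2,2-dimethyl-4-methylidenecyclohexan-1-one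
Product: 21 (R)-3-[(E)-5-hydroxy-3-methylpent-3-en-1-yl]-2,2-dimethyl-4-methylidenecyclohexan-1-one
Conditions: Bu4NF, THF, 0 °C
Reagents that add atoms: none
Why: Fluoride cleaves the Si–O bond (desilylation) without acid, so the allylic alcohol cannot ionise and the exocyclic alkene cannot migrate.

Step 14
Reactants: 22 2-hydroxy-6-methylbenzoic acid
Product: 24 1-(2-hydroxy-6-methylphenyl)ethan-1-one, via trilithium gem-diolate 23 (not isolated)
Conditions: MeLi (3.3 equiv), THF, 0 → 25 °C; then inverse quench into 1 M HCl, 0 °C
Reagents that add atoms: methyllithium, [Li]C
Why: Ketone synthesis from a carboxylic acid and an organolithium: two equivalents deprotonate the phenol and the acid, the third adds to the lithium carboxylate to give 23, which cannot add again and collapses to the ketone only on the acidic quench.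

Step 15
Reactants: 24 1-(2-hydroxy-6-methylphenyl)ethan-1-one
Product: 26 4-hydroxy-5-methyl-2H-chromen-2-one, via β-keto ester 25 (not isolated)
Conditions: NaH (3 equiv), (EtO)2CO, toluene, 110 °C; then 1 M HCl
Reagents that add atoms: diethyl carbonate, CCOC(=O)OCC
Why: Claisen-type C-acylation of the ketone enolate by the carbonate gives 25, which lactonises through the ortho phenoxide. The product leaves the equilibrium as its stabilised sodium enolate, and acid sets it free.

Step 16
Reactants: 21 (R)-3-[(E)-5-hydroxy-3-methylpent-3-en-1-yl]-2,2-dimethyl-4-methylidenecyclohexan-1-one; 26 4-hydroxy-5-methyl-2H-chromen-2-one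
Product: 27 4-{[(2E)-5-[(1R)-2,2-dimethyl-6-methylidene-3-oxocyclohexyl]-3-methylpent-2-en-1-yl]oxy}-5-methyl-2H-chromen-2-one
Conditions: PPh3, DIAD, THF, 0 → 25 °C
Reagents that add atoms: none
Why: Mitsunobu etherification: the acidic enol hydroxyl of 26 protonates the phosphine–azodicarboxylate adduct and its oxygen displaces the activated primary allylic hydroxyl by SN2 without allylic shift. The neutral, cold conditions spare the product ether from ionisation and Claisen rearrangement.

## Compound list

1 | ethyl 2,2-dimethyl-3-oxobutanoate (ethyl 2,2-dimethylacetoacetate) | CCOC(=O)C(C)(C)C(C)=O | starting material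
2 | rac-2,2-dimethylbutane-1,3-diol | CC(O)C(C)(C)CO | intermediate
3 | rac-3-hydroxy-2,2-dimethylbutanal (formed in the flask) | CC(O)C(C)(C)C=O | intermediate
4 | rac-ethyl (E)-5-hydroxy-4,4-dimethylhex-2-enoate | CCOC(=O)/C=C/C(C)(C)C(C)O | intermediate
5 | rac-(E)-4,4-dimethylhex-2-ene-1,5-diol | OC/C=C/C(C)(C)C(C)O | intermediate
6 | rac-(E)-6-(tert-butyldimethylsilyloxy)-3,3-dimethylhex-4-en-2-ol | CC(O)C(C)(C)/C=C/CO[Si](C)(C)C(C)(C)C | intermediate
7 | (E)-6-(tert-butyldimethylsilyloxy)-3,3-dimethylhex-4-en-2-one | CC(=O)C(C)(C)/C=C/CO[Si](C)(C)C(C)(C)C | intermediate
8 | 2,3-dibromopropene | C=C(Br)CBr | starting material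
9 | lithium (E)-6-(tert-butyldimethylsilyloxy)-3,3-dimethylhexa-1,4-dien-2-olate (formed in the flask) | [Li]OC(=C)C(C)(C)/C=C/CO[Si](C)(C)C(C)(C)C | intermediate
10 | (E)-8-bromo-1-(tert-butyldimethylsilyloxy)-4,4-dimethylnona-2,8-dien-5-one | C=C(Br)CCC(=O)C(C)(C)/C=C/CO[Si](C)(C)C(C)(C)C | intermediate
11 | (R)-3-[2-(tert-butyldimethylsilyloxy)ethenyl]-2,2-dimethyl-4-methylidenecyclohexan-1-one, E/Z mixture at the enol ether (formed in the flask) | C=C1CCC(=O)C(C)(C)[C@@H]1C=CO[Si](C)(C)C(C)(C)C | intermediate
12 | (R)-2-(2,2-dimethyl-6-methylidene-3-oxocyclohexyl)acetaldehyde | C=C1CCC(=O)C(C)(C)[C@@H]1CC=O | intermediate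
13 | (R)-3-(2-hydroxyethyl)-2,2-dimethyl-4-methylidenecyclohexan-1-one | C=C1CCC(=O)C(C)(C)[C@@H]1CCO | intermediate
14 | (R)-3-(2-iodoethyl)-2,2-dimethyl-4-methylidenecyclohexan-1-one | C=C1CCC(=O)C(C)(C)[C@@H]1CCI | intermediate
15 | but-2-yn-1-ol | CC#CCO | starting material
16 | tert-butyl(but-2-yn-1-yloxy)dimethylsilane | CC#CCO[Si](C)(C)C(C)(C)C | intermediate
17 | (E)-[4-(tert-butyldimethylsilyloxy)but-2-en-2-yl]chlorobis(cyclopentadienyl)zirconium (formed in the flask; rings drawn η1 in the line notation) | C/C(=C\CO[Si](C)(C)C(C)(C)C)[Zr](Cl)(C1C=CC=C1)C1C=CC=C1 | intermediate
18 | (E)-tert-butyl[(3-iodobut-2-en-1-yl)oxy]dimethylsilane | I/C(C)=C/CO[Si](C)(C)C(C)(C)C | intermediate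
19 | {2-[(1R)-2,2-dimethyl-6-methylidene-3-oxocyclohexyl]ethyl}zinc iodide (formed in the flask) | C=C1CCC(=O)C(C)(C)[C@@H]1CC[Zn]I | intermediate
20 | (R)-3-[(E)-5-(tert-butyldimethylsilyloxy)-3-methylpent-3-en-1-yl]-2,2-dimethyl-4-methylidenecyclohexan-1-one | C=C1CCC(=O)C(C)(C)[C@@H]1CC/C(C)=C/CO[Si](C)(C)C(C)(C)C | intermediate
21 | (R)-3-[(E)-5-hydroxy-3-methylpent-3-en-1-yl]-2,2-dimethyl-4-methylidenecyclohexan-1-one | C=C1CCC(=O)C(C)(C)[C@@H]1CC/C(C)=C/CO | intermediate
22 | 2-hydroxy-6-methylbenzoic acid | Cc1cccc(O)c1C(=O)O | starting material
23 | trilithium 1-(2-methyl-6-oxidophenyl)ethane-1,1-diolate (formed in the flask) | Cc1cccc(O[Li])c1C(C)(O[Li])O[Li] | intermediate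
24 | 1-(2-hydroxy-6-methylphenyl)ethan-1-one | CC(=O)c1c(C)cccc1O | intermediate
25 | ethyl 3-(2-hydroxy-6-methylphenyl)-3-oxopropanoate (formed in the flask) | CCOC(=O)CC(=O)c1c(C)cccc1O | intermediate
26 | 4-hydroxy-5-methyl-2H-chromen-2-one (4-hydroxy-5-methylcoumarin) | Cc1cccc2oc(=O)cc(O)c12 | intermediate
27 | 4-{[(2E)-5-[(1R)-2,2-dimethyl-6-methylidene-3-oxocyclohexyl]-3-methylpent-2-en-1-yl]oxy}-5-methyl-2H-chromen-2-one | C=C1CCC(=O)C(C)(C)[C@@H]1CC/C(C)=C/COc1cc(=O)oc2cccc(C)c12 | target

## Step count and least certain steps

Total step count: 16. Longest linear sequence: 12 (steps 1 to 9, then 12, 13 and 16).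

Step 7 (key step). The most likely failure is poor facial selectivity in the insertion. The alkene is E and 1,2-disubstituted, so the two faces of C6 differ only by H against the quaternary C11, and E-allylic silyl ethers are the less well differentiated class with BINAP. A second leak, β-hydride elimination at C6–H after rotation about C5–C6, leads to an achiral diene and costs material but not enantiopurity. The fallback replaces catalyst control by resolution. It sets out from 10, which is cyclised with an achiral catalyst (Pd(OAc)2, dppf, Ag3PO4, same acidic work-up) to racemic aldehyde F1. NaBH4 reduces this as in step 8 to racemic alcohol F2, and preparative chromatography of F2 on a chiral stationary phase gives the R enantiomer, which is 13, where the route is rejoined before step 9. Scalemic 13 from the BINAP run can be upgraded in the same way.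

Step 6. The most likely failure is proton transfer between product 10 and unreacted enolate 9, which opens a second alkylation at C9 and lowers the yield of the monoalkylated ketone. The fallback uses an azaenolate, which exchanges protons far less readily. It sets out from 7, which is condensed with 1,1-dimethylhydrazine to the dimethylhydrazone F3. Deprotonation with LiN(iPr)2 and alkylation with 8 give the alkylated hydrazone F4, and hydrolysis with aqueous CuCl2 at neutral pH returns to 10.

Step 2. The most likely failure is competing oxidation of the secondary hydroxyl, or retro-aldol cleavage of 3 before the ylide traps it. The fallback removes the need to distinguish the two hydroxyls. It sets out from 2, which is oxidised at both positions (Swern conditions) to 2,2-dimethyl-3-oxobutanal F5. The same ylide reacts only at the aldehyde to give ethyl (E)-4,4-dimethyl-5-oxohex-2-enoate F6, and iBu2AlH reduces ester and ketone together to come back at 5. This costs one step.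

Step 12. The most likely failure is slow zinc insertion, or loss of 19 by protonation or by addition to its own ketone before transmetalation. The fallback inverts the polarity of the coupling. It sets out from 14, now used as the electrophile, and couples it with the alkenylzirconocene 17 (taken before iodinolysis) under Pd(acac)2 and LiBr in THF/N-methylpyrrolidone at 55 °C, an alkyl–alkenyl coupling of organozirconium reagents, to come back at 20 (no new compound: F0).

Step 16. The most likely failure is ambident alkylation: attack through the lactone carbonyl oxygen or through C3 instead of the C4 oxygen, encouraged by the peri methyl group that shields O4. The fallback reverses the roles of the partners so that the bond can form only at C4. It sets out from 26, which POCl3 converts to 4-chloro-5-methyl-2H-chromen-2-one F7; the sodium alkoxide of 21 (NaH, THF, 0 °C) then adds to C4 and expels chloride (addition–elimination) to arrive at 27.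

## Further compounds

F1 | step 7 | rac-2-(2,2-dimethyl-6-methylidene-3-oxocyclohexyl)acetaldehyde | C=C1CCC(=O)C(C)(C)C1CC=O
F2 | step 7 | rac-3-(2-hydroxyethyl)-2,2-dimethyl-4-methylidenecyclohexan-1-one | C=C1CCC(=O)C(C)(C)C1CCO
F3 | step 6 | 2-[(4E)-6-(tert-butyldimethylsilyloxy)-3,3-dimethylhex-4-en-2-ylidene]-1,1-dimethylhydrazine | CC(=NN(C)C)C(C)(C)/C=C/CO[Si](C)(C)C(C)(C)C
F4 | step 6 | 2-[(2E)-8-bromo-1-(tert-butyldimethylsilyloxy)-4,4-dimethylnona-2,8-dien-5-ylidene]-1,1-dimethylhydrazine | C=C(Br)CCC(=NN(C)C)C(C)(C)/C=C/CO[Si](C)(C)C(C)(C)C
F5 | step 2 | 2,2-dimethyl-3-oxobutanal | CC(=O)C(C)(C)C=O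
F6 | step 2 | ethyl (E)-4,4-dimethyl-5-oxohex-2-enoate | CCOC(=O)/C=C/C(C)(C)C(C)=O
F0 | step 12 | none | none
F7 | step 16 | 4-chloro-5-methyl-2H-chromen-2-one | Cc1cccc2oc(=O)cc(Cl)c12
A1 | alternative 1 | (E)-5-[(1R,3S)-3-(tert-butyldimethylsilyloxy)-2,2-dimethyl-6-methylidenecyclohexyl]-3-methylpent-2-en-1-ol | C=C1CC[C@H](O[Si](C)(C)C(C)(C)C)C(C)(C)[C@@H]1CC/C(C)=C/CO
A2 | alternative 1 | tert-butyl{[(1S,3R)-3-(but-3-yn-1-yl)-2,2-dimethyl-4-methylidenecyclohexyl]oxy}dimethylsilane | C=C1CC[C@H](O[Si](C)(C)C(C)(C)C)C(C)(C)[C@@H]1CCC#C
A3 | alternative 2 | 4-methoxy-5-methyl-2H-chromen-2-one | COc1cc(=O)oc2cccc(C)c12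
A4 | alternative 2 | 4-methoxy-6-[(1E,3E)-penta-1,3-dien-1-yl]-2H-pyran-2-one | COC1=CC(=O)OC(/C=C/C=C/C)=C1
A5 | alternative 3 | (R)-2,2-dimethyl-4-methylidene-3-[2-(2-methyl-1,3-dioxolan-2-yl)ethyl]cyclohexan-1-one | C=C1CCC(=O)C(C)(C)[C@@H]1CCC2(C)OCCO2
A6 | alternative 3 | (S)-5-(chloromethyl)-3,3-dimethyl-4-[2-(2-methyl-1,3-dioxolan-2-yl)ethyl]hex-5-en-2-one | CC(=O)C(C)(C)[C@H](CCC1(C)OCCO1)C(=C)CCl
A7 | alternative 3 | (S)-limonene, (4S)-1-methyl-4-(prop-1-en-2-yl)cyclohex-1-ene | CC1=CC[C@H](CC1)C(=C)C
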